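**Retrosynthetic overview**
- The target comes from its C2,C14-diacetate by lipase-catalysed removal of the primary acetate only; the diacetate comes from the macrocyclic C8 alcohol by methacrylation, desilylation and acetylation.
- The ten-membered carbocycle is the second ring formed, by ring-closing metathesis at C1=C10 on a diene that already carries the trans-lactone and all four stereocentres.
- The C7–C8 bond and the α-methylene-γ-lactone come from a CrCl2-mediated allylation of a β,γ-unsaturated aldehyde (fragment B) with a 3-(bromomethyl)butenolide (fragment A); C8 is then inverted by a Mitsunobu reaction.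
- The butenolide is the first ring formed, by carbonylative lactonization of a Z-iodoallylic alcohol. That alcohol comes from zinc-catalysed asymmetric alkynylation of an enal (C6), carboalumination (E-C4=C5) and phosphoric-acid-catalysed propargylation of crotonaldehyde (C2, first stereocentre).
- Fragment B comes from 2-methylidenepropane-1,3-diol by monosilylation, bromination, zinc Barbier hydroxymethylation and oxidation.

Assumption: atoms are located by germacrane numbering (ring C1–C10, lactone carbons C11–C13, C14 = CH2O on C10, C15 = methyl on C4); the catalyst and ligand antipodes in steps 1 and 5 are assigned by analogy with simple aldehydes and would be confirmed by Mosher analysis; TBS = tert-butyldimethylsilyl, PMB = 4-methoxybenzyl.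

**Fragment A**

Step 1
Reactants: 1 (E)-but-2-enal (crotonaldehyde); 2 allenylboronic acid pinacol ester (4,4,5,5-tetramethyl-2-(propa-1,2-dien-1-yl)-1,3,2-dioxaborolane)
Product: 4 (4S,5E)-hept-5-en-1-yn-4-ol, via pinacol borate ester 3 (not isolated)
Conditions: (S)-3,3'-bis(2,4,6-triisopropylphenyl)-1,1'-binaphthyl-2,2'-diyl hydrogen phosphate (5 mol %), 4 Å MS, toluene, −30 °C; aqueous work-up
Reagents that add atoms: none
Why: Chiral-phosphoric-acid-catalysed allenylboration (asymmetric propargylation): the acid activates the boronate in a closed six-membered transition state and leaves only the Si face of the aldehyde open, so this catalytic step sets the first stereocentre (C2, S) from two achiral partners, the borate ester being hydrolysed on work-up.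

Step 2
Reactants: 4 (4S,5E)-hept-5-en-1-yn-4-ol
Product: 5 tert-butyl{[(4S,5E)-hept-5-en-1-yn-4-yl]oxy}dimethylsilane
Conditions: TBSCl, imidazole, DMF, 0 °C → rt
Reagents that add atoms: tert-butyldimethylsilyl chloride, CC(C)(C)[Si](C)(C)Cl
Why: Standard silylation of a secondary alcohol; the TBS ether withstands the organoaluminium, hydride, chromium and ruthenium steps that follow and leaves C2 untouched.

Step 3
Reactants: 5 tert-butyl{[(4S,5E)-hept-5-en-1-yn-4-yl]oxy}dimethylsilane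
Product: 7 (2E,5S,6E)-5-{[tert-butyl(dimethyl)silyl]oxy}-3-methylocta-2,6-dien-1-ol, via alkenyldimethylalane 6 (not isolated)
Conditions: Me3Al (2.5 equiv), Cp2ZrCl2 (0.25 equiv), CH2Cl2, 0 °C → rt; then (CH2O)n, THF, 0 °C → rt; aq. potassium sodium tartrate
Reagents that add atoms: trimethylaluminium, C[Al](C)C; paraformaldehyde (as formaldehyde), C=O
Why: Negishi zirconium-catalysed carboalumination: Me–Al adds syn across the terminal alkyne with methyl on the internal carbon, and the alkenylalane is hydroxymethylated with retention, which fixes the E geometry of C4=C5 (the disubstituted propenyl alkene is inert).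

Step 4
Reactants: 7 (2E,5S,6E)-5-{[tert-butyl(dimethyl)silyl]oxy}-3-methylocta-2,6-dien-1-ol
Product: 8 (2E,5S,6E)-5-{[tert-butyl(dimethyl)silyl]oxy}-3-methylocta-2,6-dienal
Conditions: MnO2 (15 equiv), CH2Cl2, rt
Reagents that add atoms: none
Why: Chemoselective MnO2 oxidation of the primary allylic alcohol to the enal without E/Z isomerisation or attack on the silyl ether.

Step 5
Reactants: 8 (2E,5S,6E)-5-{[tert-butyl(dimethyl)silyl]oxy}-3-methylocta-2,6-dienal; 9 4-methoxybenzyl propargyl ether (1-methoxy-4-[(prop-2-yn-1-yloxy)methyl]benzene)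
Product: 11 (4R,5E,8S,9E)-8-{[tert-butyl(dimethyl)silyl]oxy}-1-[(4-methoxyphenyl)methoxy]-6-methylundeca-5,9-dien-2-yn-4-ol, via alkynyl(methyl)zinc reagent 10 (not isolated)
Conditions: Me2Zn (3 equiv), 9 (3 equiv), (S,S)-2,6-bis{[2-(hydroxydiphenylmethyl)pyrrolidin-1-yl]methyl}-4-methylphenol (ProPhenol ligand, 20 mol %), Ph3PO (40 mol %), toluene, 0 → 4 °C; aqueous work-up
Reagents that add atoms: none
Why: Zinc–ProPhenol asymmetric alkynylation (Trost): the dinuclear zinc complex of the (S,S)-ligand binds both alkynyl and enal and delivers the alkyne to the Si face, setting C6 (R) under catalyst control far from C2; the minor diastereomer is removed by chromatography, which also raises the enantiomeric purity.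

Step 6
Reactants: 11 (4R,5E,8S,9E)-8-{[tert-butyl(dimethyl)silyl]oxy}-1-[(4-methoxyphenyl)methoxy]-6-methylundeca-5,9-dien-2-yn-4-ol
Product: 13 (2Z,4R,5E,8S,9E)-8-{[tert-butyl(dimethyl)silyl]oxy}-2-iodo-1-[(4-methoxyphenyl)methoxy]-6-methylundeca-2,5,9-trien-4-ol, via cyclic sodium alkenylaluminate 12 (not isolated)
Conditions: NaAlH2(OCH2CH2OMe)2, THF, 0 °C; then I2, THF, −78 → 0 °C; aq. Na2S2O3, aq. potassium sodium tartrate
Reagents that add atoms: iodine, II
Why: Hydroxyl-directed trans-hydroalumination followed by iodinolysis with retention: hydride goes to the alkyne carbon next to the carbinol and aluminium (then iodine) to the distal carbon, giving the Z-iodoalkene with iodine cis to the carbinol carbon, while keeping the aluminate at or below 0 °C avoids β-elimination of the PMB ether to an allene.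

Step 7
Reactants: 13 (2Z,4R,5E,8S,9E)-8-{[tert-butyl(dimethyl)silyl]oxy}-2-iodo-1-[(4-methoxyphenyl)methoxy]-6-methylundeca-2,5,9-trien-4-ol
Product: 14 (5R)-5-[(1E,4S,5E)-4-{[tert-butyl(dimethyl)silyl]oxy}-2-methylhepta-1,5-dien-1-yl]-3-{[(4-methoxyphenyl)methoxy]methyl}furan-2(5H)-one
Conditions: PdCl2(PPh3)2 (5 mol %), CO (1 atm), K2CO3, THF, rt
Reagents that add atoms: carbon monoxide, [C-]#[O+]
Why: Palladium-catalysed cyclocarbonylation: oxidative addition of zerovalent palladium to the C–I bond, CO insertion and capture of the acylpalladium by the cis hydroxyl close the butenolide (the first ring) without touching C6.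

Step 8
Reactants: 14 (5R)-5-[(1E,4S,5E)-4-{[tert-butyl(dimethyl)silyl]oxy}-2-methylhepta-1,5-dien-1-yl]-3-{[(4-methoxyphenyl)methoxy]methyl}furan-2(5H)-one
Product: 15 (5R)-5-[(1E,4S,5E)-4-{[tert-butyl(dimethyl)silyl]oxy}-2-methylhepta-1,5-dien-1-yl]-3-(hydroxymethyl)furan-2(5H)-one
Conditions: DDQ (2,3-dichloro-5,6-dicyano-1,4-benzoquinone), CH2Cl2/pH 7 phosphate buffer, 0 °C
Reagents that add atoms: none
Why: Oxidative cleavage of the PMB ether by DDQ via the benzylic oxocarbenium ion; silyl ether, alkenes and butenolide are inert.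

Step 9
Reactants: 15 (5R)-5-[(1E,4S,5E)-4-{[tert-butyl(dimethyl)silyl]oxy}-2-methylhepta-1,5-dien-1-yl]-3-(hydroxymethyl)furan-2(5H)-one
Product: 16 (5R)-3-(bromomethyl)-5-[(1E,4S,5E)-4-{[tert-butyl(dimethyl)silyl]oxy}-2-methylhepta-1,5-dien-1-yl]furan-2(5H)-one
Conditions: CBr4, PPh3, CH2Cl2, 0 °C
Reagents that add atoms: carbon tetrabromide, BrC(Br)(Br)Br
Why: Appel reaction converts the primary allylic alcohol into the bromide under neutral conditions.

**Fragment B**

Step 10
Reactants: 17 2-methylidenepropane-1,3-diol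
Product: 19 2-({[tert-butyl(dimethyl)silyl]oxy}methyl)prop-2-en-1-ol, via sodium monoalkoxide 18 (not isolated)
Conditions: NaH (1.0 equiv), THF, 0 °C → rt; then TBSCl (1.0 equiv)
Reagents that add atoms: tert-butyldimethylsilyl chloride, CC(C)(C)[Si](C)(C)Cl
Why: Monosilylation through the sparingly soluble sodium monoalkoxide (Williamson-type silylation), which reacts once and leaves the second hydroxyl free; no stereocentre.

Step 11
Reactants: 19 2-({[tert-butyl(dimethyl)silyl]oxy}methyl)prop-2-en-1-ol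
Product: 20 {[2-(bromomethyl)prop-2-en-1-yl]oxy}(tert-butyl)dimethylsilane
Conditions: CBr4, PPh3, CH2Cl2, 0 °C
Reagents that add atoms: carbon tetrabromide, BrC(Br)(Br)Br
Why: Appel reaction on the allylic alcohol; the allyl unit is symmetric, so SN2 and SN2' give the same bromide.

Step 12
Reactants: 20 {[2-(bromomethyl)prop-2-en-1-yl]oxy}(tert-butyl)dimethylsilane
Product: 22 3-({[tert-butyl(dimethyl)silyl]oxy}methyl)but-3-en-1-ol, via allylzinc bromide 21 (not isolated)
Conditions: Zn dust, 37 % aq. HCHO, THF, rt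
Reagents that add atoms: formaldehyde, C=O
Why: Zinc Barbier hydroxymethylation in water: the allylzinc adds to formaldehyde, and because both allyl termini are equivalent a single homoallylic alcohol with the 1,1-disubstituted alkene results.

Step 13
Reactants: 22 3-({[tert-butyl(dimethyl)silyl]oxy}methyl)but-3-en-1-ol
Product: 23 3-({[tert-butyl(dimethyl)silyl]oxy}methyl)but-3-enal
Conditions: Dess–Martin periodinane, NaHCO3, CH2Cl2, 0 °C; used crude at once
Reagents that add atoms: none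
Why: Buffered Dess–Martin oxidation gives the β,γ-unsaturated aldehyde under neutral conditions that do not move the alkene into conjugation; it is used without purification.

**Union and completion**

Step 14
Reactants: 16 (5R)-3-(bromomethyl)-5-[(1E,4S,5E)-4-{[tert-butyl(dimethyl)silyl]oxy}-2-methylhepta-1,5-dien-1-yl]furan-2(5H)-one; 23 3-({[tert-butyl(dimethyl)silyl]oxy}methyl)but-3-enal
Product: 25 (4R,5R)-4-[(1S)-3-({[tert-butyl(dimethyl)silyl]oxy}methyl)-1-hydroxybut-3-en-1-yl]-5-[(1E,4S,5E)-4-{[tert-butyl(dimethyl)silyl]oxy}-2-methylhepta-1,5-dien-1-yl]-3-methylidenedihydrofuran-2(3H)-one, via allylchromium dichloride 24 (not isolated)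
Conditions: CrCl2 (4 equiv), 23 (1.5 equiv), THF, 0 °C → rt; aqueous work-up
Reagents that add atoms: none
Why: Chromium-mediated Barbier (Nozaki–Hiyama-type) allylation: the allylchromium attacks through its γ-carbon (C7) on the face of the butenolide opposite the C6 side chain, giving the trans lactone (C7, R) and the exocyclic methylene, and the ring-locked allyl geometry in a Zimmerman–Traxler chair gives the 7,8-anti (8S) carbinol.

Step 15
Reactants: 25 (4R,5R)-4-[(1S)-3-({[tert-butyl(dimethyl)silyl]oxy}methyl)-1-hydroxybut-3-en-1-yl]-5-[(1E,4S,5E)-4-{[tert-butyl(dimethyl)silyl]oxy}-2-methylhepta-1,5-dien-1-yl]-3-methylidenedihydrofuran-2(3H)-one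
Product: 26 (1R)-3-({[tert-butyl(dimethyl)silyl]oxy}methyl)-1-[(2R,3R)-2-[(1E,4S,5E)-4-{[tert-butyl(dimethyl)silyl]oxy}-2-methylhepta-1,5-dien-1-yl]-4-methylidene-5-oxooxolan-3-yl]but-3-en-1-yl formate
Conditions: PPh3 and diisopropyl azodicarboxylate (premixed, 0 °C), HCO2H, THF, 0 °C → rt
Reagents that add atoms: formic acid, O=CO
Why: Mitsunobu reaction: SN2 displacement of the alkoxyphosphonium by the small, acidic formate inverts C8 to the required R configuration and leaves an ester that is inert to metathesis.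

Step 16
Reactants: 26 (1R)-3-({[tert-butyl(dimethyl)silyl]oxy}methyl)-1-[(2R,3R)-2-[(1E,4S,5E)-4-{[tert-butyl(dimethyl)silyl]oxy}-2-methylhepta-1,5-dien-1-yl]-4-methylidene-5-oxooxolan-3-yl]but-3-en-1-yl formate
Product: 27 (3aR,4R,6E,8S,10E,11aR)-8-{[tert-butyl(dimethyl)silyl]oxy}-6-({[tert-butyl(dimethyl)silyl]oxy}methyl)-10-methyl-3-methylidene-2-oxo-2,3,3a,4,5,8,9,11a-octahydrocyclodeca[b]furan-4-yl formate
Conditions: second-generation Hoveyda–Grubbs catalyst (15 mol %, in portions), toluene (1 mM), 90 °C, argon sparge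
Reagents that add atoms: none
Why: Ring-closing metathesis: the ruthenium carbene formed at the propenyl group closes onto the 1,1-disubstituted alkene with loss of propene, and the new trisubstituted C1=C10 bond forms with C2 and C9 cis because a trans-cycloalkene in a ten-membered ring that already holds an E-alkene and a trans-fused lactone is far more strained; the electron-poor α-methylene lactone does not take part.

Step 17
Reactants: 27 (3aR,4R,6E,8S,10E,11aR)-8-{[tert-butyl(dimethyl)silyl]oxy}-6-({[tert-butyl(dimethyl)silyl]oxy}methyl)-10-methyl-3-methylidene-2-oxo-2,3,3a,4,5,8,9,11a-octahydrocyclodeca[b]furan-4-yl formate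
Product: 28 (3aR,4R,6E,8S,10E,11aR)-8-{[tert-butyl(dimethyl)silyl]oxy}-6-({[tert-butyl(dimethyl)silyl]oxy}methyl)-4-hydroxy-10-methyl-3-methylidene-3a,4,5,8,9,11a-hexahydrocyclodeca[b]furan-2(3H)-one
Conditions: KHCO3 (0.3 equiv), MeOH, 0 °C
Reagents that add atoms: none
Why: Base-catalysed transesterification: a formate is methanolysed orders of magnitude faster than the lactone or silyl ethers react, and bicarbonate is too weak to add methanol to the α-methylene lactone.

Step 18
Reactants: 28 (3aR,4R,6E,8S,10E,11aR)-8-{[tert-butyl(dimethyl)silyl]oxy}-6-({[tert-butyl(dimethyl)silyl]oxy}methyl)-4-hydroxy-10-methyl-3-methylidene-3a,4,5,8,9,11a-hexahydrocyclodeca[b]furan-2(3H)-one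
Product: 29 (3aR,4R,6E,8S,10E,11aR)-8-{[tert-butyl(dimethyl)silyl]oxy}-6-({[tert-butyl(dimethyl)silyl]oxy}methyl)-10-methyl-3-methylidene-2-oxo-2,3,3a,4,5,8,9,11a-octahydrocyclodeca[b]furan-4-yl 2-methylprop-2-enoate
Conditions: methacrylic anhydride, Et3N, 4-(dimethylamino)pyridine (cat.), CH2Cl2, 0 °C → rt
Reagents that add atoms: methacrylic anhydride, C=C(C)C(=O)OC(=O)C(C)=C
Why: Acyl transfer catalysed by 4-(dimethylamino)pyridine esterifies the C8 hydroxyl with retention of the configuration set in step 15.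

Step 19
Reactants: 29 (3aR,4R,6E,8S,10E,11aR)-8-{[tert-butyl(dimethyl)silyl]oxy}-6-({[tert-butyl(dimethyl)silyl]oxy}methyl)-10-methyl-3-methylidene-2-oxo-2,3,3a,4,5,8,9,11a-octahydrocyclodeca[b]furan-4-yl 2-methylprop-2-enoate
Product: 30 (3aR,4R,6E,8S,10E,11aR)-8-hydroxy-6-(hydroxymethyl)-10-methyl-3-methylidene-2-oxo-2,3,3a,4,5,8,9,11a-octahydrocyclodeca[b]furan-4-yl 2-methylprop-2-enoate
Conditions: HF·pyridine, pyridine, THF, 0 °C → rt
Reagents that add atoms: none
Why: Fluoride-mediated desilylation buffered with pyridine removes both TBS ethers without affecting the esters or the conjugated lactone.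

Step 20
Reactants: 30 (3aR,4R,6E,8S,10E,11aR)-8-hydroxy-6-(hydroxymethyl)-10-methyl-3-methylidene-2-oxo-2,3,3a,4,5,8,9,11a-octahydrocyclodeca[b]furan-4-yl 2-methylprop-2-enoate
Product: 31 (3aR,4R,6E,8S,10E,11aR)-8-(acetyloxy)-6-[(acetyloxy)methyl]-10-methyl-3-methylidene-2-oxo-2,3,3a,4,5,8,9,11a-octahydrocyclodeca[b]furan-4-yl 2-methylprop-2-enoate
Conditions: Ac2O, pyridine, 4-(dimethylamino)pyridine (cat.), CH2Cl2, 0 °C → rt
Reagents that add atoms: acetic anhydride, CC(=O)OC(C)=O
Why: Exhaustive acetylation of the primary and the secondary allylic alcohol.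

Step 21
Reactants: 31 (3aR,4R,6E,8S,10E,11aR)-8-(acetyloxy)-6-[(acetyloxy)methyl]-10-methyl-3-methylidene-2-oxo-2,3,3a,4,5,8,9,11a-octahydrocyclodeca[b]furan-4-yl 2-methylprop-2-enoate
Product: 32 (3aR,4R,6E,8S,10E,11aR)-8-(acetyloxy)-6-(hydroxymethyl)-10-methyl-3-methylidene-2-oxo-2,3,3a,4,5,8,9,11a-octahydrocyclodeca[b]furan-4-yl 2-methylprop-2-enoate (CNP0138477.2)
Conditions: lipase (immobilized Candida antarctica lipase B), n-BuOH (5 equiv), MTBE, 35 °C
Reagents that add atoms: none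
Why: Lipase-catalysed regioselective transesterification (alcoholysis): the serine hydrolase accepts the unhindered primary allylic acetate but not the ring-bound secondary acetate at C2, the methacrylate or the lactone, and the neutral, non-nucleophilic medium spares both Michael acceptors, releasing the C14 hydroxyl of the target.

**Compound list**
1 | (E)-but-2-enal (crotonaldehyde) | C/C=C/C=O | starting material
2 | allenylboronic acid pinacol ester | C=C=CB1OC(C)(C)C(C)(C)O1 | starting material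
3 | 2-{[(4S,5E)-hept-5-en-1-yn-4-yl]oxy}-4,4,5,5-tetramethyl-1,3,2-dioxaborolane (formed in the flask) | C/C=C/[C@@H](OB1OC(C)(C)C(C)(C)O1)CC#C | intermediate
4 | (4S,5E)-hept-5-en-1-yn-4-ol | C/C=C/[C@@H](O)CC#C | intermediate
5 | tert-butyl{[(4S,5E)-hept-5-en-1-yn-4-yl]oxy}dimethylsilane | C/C=C/[C@@H](O[Si](C)(C)C(C)(C)C)CC#C | intermediate
6 | [(1E,4S,5E)-4-{[tert-butyl(dimethyl)silyl]oxy}-2-methylhepta-1,5-dien-1-yl]dimethylalane (formed in the flask) | C/C=C/[C@@H](O[Si](C)(C)C(C)(C)C)C/C(C)=C/[Al](C)C | intermediate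
7 | (2E,5S,6E)-5-{[tert-butyl(dimethyl)silyl]oxy}-3-methylocta-2,6-dien-1-ol | C/C=C/[C@@H](O[Si](C)(C)C(C)(C)C)C/C(C)=C/CO | intermediate
8 | (2E,5S,6E)-5-{[tert-butyl(dimethyl)silyl]oxy}-3-methylocta-2,6-dienal | C/C=C/[C@@H](O[Si](C)(C)C(C)(C)C)C/C(C)=C/C=O | intermediate
9 | 4-methoxybenzyl propargyl ether | C#CCOCc1ccc(OC)cc1 | starting material
10 | {3-[(4-methoxyphenyl)methoxy]prop-1-yn-1-yl}(methyl)zinc (formed in the flask) | C[Zn]C#CCOCc1ccc(OC)cc1 | intermediate
11 | (4R,5E,8S,9E)-8-{[tert-butyl(dimethyl)silyl]oxy}-1-[(4-methoxyphenyl)methoxy]-6-methylundeca-5,9-dien-2-yn-4-ol | C/C=C/[C@@H](O[Si](C)(C)C(C)(C)C)C/C(C)=C/[C@@H](O)C#CCOCc1ccc(OC)cc1 | intermediate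
12 | sodium salt of the five-membered cyclic aluminate in which Al carries two 2-methoxyethoxy groups and is bonded to the C4 oxygen and to C2 of the (Z)-alkene of 11 after hydride addition at C3 (formed in the flask) | C/C=C/[C@@H](O[Si](C)(C)C(C)(C)C)C/C(C)=C/[C@H]1O[Al-](OCCOC)(OCCOC)C(COCc2ccc(OC)cc2)=C1.[Na+] | intermediate
13 | (2Z,4R,5E,8S,9E)-8-{[tert-butyl(dimethyl)silyl]oxy}-2-iodo-1-[(4-methoxyphenyl)methoxy]-6-methylundeca-2,5,9-trien-4-ol | C/C=C/[C@@H](O[Si](C)(C)C(C)(C)C)C/C(C)=C/[C@@H](O)/C=C(\I)COCc1ccc(OC)cc1 | intermediate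
14 | (5R)-5-[(1E,4S,5E)-4-{[tert-butyl(dimethyl)silyl]oxy}-2-methylhepta-1,5-dien-1-yl]-3-{[(4-methoxyphenyl)methoxy]methyl}furan-2(5H)-one | C/C=C/[C@@H](O[Si](C)(C)C(C)(C)C)C/C(C)=C/[C@H]1OC(=O)C(COCc2ccc(OC)cc2)=C1 | intermediate
15 | (5R)-5-[(1E,4S,5E)-4-{[tert-butyl(dimethyl)silyl]oxy}-2-methylhepta-1,5-dien-1-yl]-3-(hydroxymethyl)furan-2(5H)-one | C/C=C/[C@@H](O[Si](C)(C)C(C)(C)C)C/C(C)=C/[C@H]1OC(=O)C(CO)=C1 | intermediate
16 | (5R)-3-(bromomethyl)-5-[(1E,4S,5E)-4-{[tert-butyl(dimethyl)silyl]oxy}-2-methylhepta-1,5-dien-1-yl]furan-2(5H)-one | C/C=C/[C@@H](O[Si](C)(C)C(C)(C)C)C/C(C)=C/[C@H]1OC(=O)C(CBr)=C1 | intermediate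
17 | 2-methylidenepropane-1,3-diol | C=C(CO)CO | starting material
18 | sodium 2-(hydroxymethyl)prop-2-en-1-olate (formed in the flask) | C=C(CO)C[O-].[Na+] | intermediate
19 | 2-({[tert-butyl(dimethyl)silyl]oxy}methyl)prop-2-en-1-ol | C=C(CO)CO[Si](C)(C)C(C)(C)C | intermediate
20 | {[2-(bromomethyl)prop-2-en-1-yl]oxy}(tert-butyl)dimethylsilane | C=C(CBr)CO[Si](C)(C)C(C)(C)C | intermediate
21 | bromo[2-({[tert-butyl(dimethyl)silyl]oxy}methyl)prop-2-en-1-yl]zinc (formed in the flask) | C=C(C[Zn]Br)CO[Si](C)(C)C(C)(C)C | intermediate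
22 | 3-({[tert-butyl(dimethyl)silyl]oxy}methyl)but-3-en-1-ol | C=C(CCO)CO[Si](C)(C)C(C)(C)C | intermediate
23 | 3-({[tert-butyl(dimethyl)silyl]oxy}methyl)but-3-enal | C=C(CC=O)CO[Si](C)(C)C(C)(C)C | intermediate
24 | dichloro{[(5R)-5-[(1E,4S,5E)-4-{[tert-butyl(dimethyl)silyl]oxy}-2-methylhepta-1,5-dien-1-yl]-2-oxo-2,5-dihydrofuran-3-yl]methyl}chromium (formed in the flask) | C/C=C/[C@@H](O[Si](C)(C)C(C)(C)C)C/C(C)=C/[C@H]1OC(=O)C(C[Cr](Cl)Cl)=C1 | intermediate
25 | (4R,5R)-4-[(1S)-3-({[tert-butyl(dimethyl)silyl]oxy}methyl)-1-hydroxybut-3-en-1-yl]-5-[(1E,4S,5E)-4-{[tert-butyl(dimethyl)silyl]oxy}-2-methylhepta-1,5-dien-1-yl]-3-methylidenedihydrofuran-2(3H)-one | C/C=C/[C@@H](O[Si](C)(C)C(C)(C)C)C/C(C)=C/[C@H]1OC(=O)C(=C)[C@@H]1[C@@H](O)CC(=C)CO[Si](C)(C)C(C)(C)C | intermediate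
26 | (1R)-3-({[tert-butyl(dimethyl)silyl]oxy}methyl)-1-[(2R,3R)-2-[(1E,4S,5E)-4-{[tert-butyl(dimethyl)silyl]oxy}-2-methylhepta-1,5-dien-1-yl]-4-methylidene-5-oxooxolan-3-yl]but-3-en-1-yl formate | C/C=C/[C@@H](O[Si](C)(C)C(C)(C)C)C/C(C)=C/[C@H]1OC(=O)C(=C)[C@@H]1[C@H](OC=O)CC(=C)CO[Si](C)(C)C(C)(C)C | intermediate
27 | (3aR,4R,6E,8S,10E,11aR)-8-{[tert-butyl(dimethyl)silyl]oxy}-6-({[tert-butyl(dimethyl)silyl]oxy}methyl)-10-methyl-3-methylidene-2-oxo-2,3,3a,4,5,8,9,11a-octahydrocyclodeca[b]furan-4-yl formate | O=CO[C@@H]1C/C(CO[Si](C)(C)C(C)(C)C)=C\[C@@H](O[Si](C)(C)C(C)(C)C)C/C(C)=C/[C@H]2OC(=O)C(=C)[C@@H]21 | intermediate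
28 | (3aR,4R,6E,8S,10E,11aR)-8-{[tert-butyl(dimethyl)silyl]oxy}-6-({[tert-butyl(dimethyl)silyl]oxy}methyl)-4-hydroxy-10-methyl-3-methylidene-3a,4,5,8,9,11a-hexahydrocyclodeca[b]furan-2(3H)-one | O[C@@H]1C/C(CO[Si](C)(C)C(C)(C)C)=C\[C@@H](O[Si](C)(C)C(C)(C)C)C/C(C)=C/[C@H]2OC(=O)C(=C)[C@@H]21 | intermediate
29 | (3aR,4R,6E,8S,10E,11aR)-8-{[tert-butyl(dimethyl)silyl]oxy}-6-({[tert-butyl(dimethyl)silyl]oxy}methyl)-10-methyl-3-methylidene-2-oxo-2,3,3a,4,5,8,9,11a-octahydrocyclodeca[b]furan-4-yl 2-methylprop-2-enoate | C=C(C)C(=O)O[C@@H]1C/C(CO[Si](C)(C)C(C)(C)C)=C\[C@@H](O[Si](C)(C)C(C)(C)C)C/C(C)=C/[C@H]2OC(=O)C(=C)[C@@H]21 | intermediate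
30 | (3aR,4R,6E,8S,10E,11aR)-8-hydroxy-6-(hydroxymethyl)-10-methyl-3-methylidene-2-oxo-2,3,3a,4,5,8,9,11a-octahydrocyclodeca[b]furan-4-yl 2-methylprop-2-enoate | C=C(C)C(=O)O[C@@H]1C/C(CO)=C\[C@@H](O)C/C(C)=C/[C@H]2OC(=O)C(=C)[C@@H]21 | intermediate
31 | (3aR,4R,6E,8S,10E,11aR)-8-(acetyloxy)-6-[(acetyloxy)methyl]-10-methyl-3-methylidene-2-oxo-2,3,3a,4,5,8,9,11a-octahydrocyclodeca[b]furan-4-yl 2-methylprop-2-enoate | C=C(C)C(=O)O[C@@H]1C/C(COC(C)=O)=C\[C@@H](OC(C)=O)C/C(C)=C/[C@H]2OC(=O)C(=C)[C@@H]21 | intermediate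
32 | (3aR,4R,6E,8S,10E,11aR)-8-(acetyloxy)-6-(hydroxymethyl)-10-methyl-3-methylidene-2-oxo-2,3,3a,4,5,8,9,11a-octahydrocyclodeca[b]furan-4-yl 2-methylprop-2-enoate (CNP0138477.2) | C=C(C)C(=O)O[C@@H]1C/C(CO)=C\[C@@H](OC(C)=O)C/C(C)=C/[C@H]2OC(=O)C(=C)[C@@H]21 | target

**Totals**
Total step count: 21. Longest linear sequence: 17 steps (steps 1–9 and 14–21); fragment B takes 4 steps (10–13).

**Steps most likely to fail, with fallbacks**

Step 16 (ring-closing metathesis). Both reacting alkenes carry a bulky allylic silyl ether and the ring is strained, so oligomers or the ring-trans alkene may result. The fallback sets out from 26 and comes back to the route at 31. The silyl groups are exchanged before ring closure: HF·pyridine gives the acyclic diol formate F3, and Ac2O/pyridine gives the acyclic diacetate formate F4, whose small allylic acetates leave both alkenes accessible. Ring-closing metathesis of F4 with the same ruthenium catalyst gives the macrocyclic diacetate formate F5. Brief KHCO3 in MeOH at 0 °C removes only the formate and gives the macrocyclic diacetate alcohol F6, and methacrylic anhydride with 4-(dimethylamino)pyridine then gives 31.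

Step 14 (chromium allylation). The β,γ-unsaturated aldehyde is labile and the level of control at C8 is the least certain element of the route. The fallback sets out from 16 and 23 and comes back at 26. The coupling is run as an aqueous zinc Barbier reaction (Zn dust, THF/saturated aq. NH4Cl), which keeps the addition trans to the C6 side chain but passes through a looser transition state. Whatever 8R-epimeric carbinol F1 is formed is separated and formylated with retention (acetic formic anhydride, pyridine, 0 °C) to give 26, while the 8S epimer 25 goes on through step 15, so both epimers converge.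

Step 15 (Mitsunobu inversion). Elimination towards the conjugated diene can compete at this β-branched carbinol. The fallback sets out from 25 and comes back at 26. Inversion is done in two stages: chloromethanesulfonyl chloride and pyridine give the C8 chloromethanesulfonate F2, which caesium formate with 18-crown-6 in toluene displaces by SN2.

**Further compounds**
F1 | step 14 | (4R,5R)-4-[(1R)-3-({[tert-butyl(dimethyl)silyl]oxy}methyl)-1-hydroxybut-3-en-1-yl]-5-[(1E,4S,5E)-4-{[tert-butyl(dimethyl)silyl]oxy}-2-methylhepta-1,5-dien-1-yl]-3-methylidenedihydrofuran-2(3H)-one | C/C=C/[C@@H](O[Si](C)(C)C(C)(C)C)C/C(C)=C/[C@H]1OC(=O)C(=C)[C@@H]1[C@H](O)CC(=C)CO[Si](C)(C)C(C)(C)C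
F2 | step 15 | (1S)-3-({[tert-butyl(dimethyl)silyl]oxy}methyl)-1-[(2R,3S)-2-[(1E,4S,5E)-4-{[tert-butyl(dimethyl)silyl]oxy}-2-methylhepta-1,5-dien-1-yl]-4-methylidene-5-oxooxolan-3-yl]but-3-en-1-yl chloromethanesulfonate | C/C=C/[C@@H](O[Si](C)(C)C(C)(C)C)C/C(C)=C/[C@H]1OC(=O)C(=C)[C@@H]1[C@@H](OS(=O)(=O)CCl)CC(=C)CO[Si](C)(C)C(C)(C)C
F3 | step 16 | (1R)-1-[(2R,3R)-2-[(1E,4S,5E)-4-hydroxy-2-methylhepta-1,5-dien-1-yl]-4-methylidene-5-oxooxolan-3-yl]-3-(hydroxymethyl)but-3-en-1-yl formate | C/C=C/[C@@H](O)C/C(C)=C/[C@H]1OC(=O)C(=C)[C@@H]1[C@H](OC=O)CC(=C)CO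
F4 | step 16 | (1R)-3-[(acetyloxy)methyl]-1-[(2R,3R)-2-[(1E,4S,5E)-4-(acetyloxy)-2-methylhepta-1,5-dien-1-yl]-4-methylidene-5-oxooxolan-3-yl]but-3-en-1-yl formate | C/C=C/[C@@H](OC(C)=O)C/C(C)=C/[C@H]1OC(=O)C(=C)[C@@H]1[C@H](OC=O)CC(=C)COC(C)=O
F5 | step 16 | (3aR,4R,6E,8S,10E,11aR)-8-(acetyloxy)-6-[(acetyloxy)methyl]-10-methyl-3-methylidene-2-oxo-2,3,3a,4,5,8,9,11a-octahydrocyclodeca[b]furan-4-yl formate | O=CO[C@@H]1C/C(COC(C)=O)=C\[C@@H](OC(C)=O)C/C(C)=C/[C@H]2OC(=O)C(=C)[C@@H]21
F6 | step 16 | [(3aR,4R,6E,8S,10E,11aR)-8-(acetyloxy)-4-hydroxy-10-methyl-3-methylidene-2-oxo-2,3,3a,4,5,8,9,11a-octahydrocyclodeca[b]furan-6-yl]methyl acetate | O[C@@H]1C/C(COC(C)=O)=C\[C@@H](OC(C)=O)C/C(C)=C/[C@H]2OC(=O)C(=C)[C@@H]21
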